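## Retrosynthetic overview

1. 17 ⇐ 16 by global desilylation. Rings A and B are bought, so ring C is the only ring that has to be made.
2. Ring C of 16 (O1, C2, C3, C4, C4a, C8a) ⇐ the seven-membered 1,3-dioxepine ring of 14 (O1, C2, O3, C3, C4, C4a, C8a). A catalytic, enantioconvergent 1,2 shift of C2 from O3 to C3 forms C2–C3, sets C2 and C3, and releases the C4 ketone and the 3-oxygen in one isomerisation.
3. Enabling feature: in ring C the benzylic carbon C2 (bearing O1 and the electron-rich ring B) stands next to C3, which bears O3 and is alpha to the C4 carbonyl. With a C2–O3 bond in place of C2–C3, C2 becomes the acetal carbon of 4-hydroxybenzaldehyde (latent cation) and C3=C4 an enol silane (latent nucleophile), both inside one ring.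
4. 14 ⇐ ketone 12 ⇐ transacetalisation of omega-hydroxyacetophenone 8 with acetal 10. 8 ⇐ phloroacetophenone 1 and geranyl bromide 2 (C-geranylation, MOM/methyl differentiation of the three phenols, Davis oxidation).
5. Order of ring formation: seven-membered dioxepinone ring (step 7), then ring C by contraction (step 10).

Key step: step 10

**Remarks**
- O1, C2, C3, C4, C4a, C8a, O3 (oxygen on C3) and O4 (oxygen on C4) follow the flavonoid numbering of 17. They denote the same atoms in all precursors.
- Locants such as 2-OH, 4-OH and 6-OH in steps 2 to 7 follow acetophenone numbering.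
- Geranyl = (2E)-3,7-dimethylocta-2,6-dien-1-yl. MOM = methoxymethyl. TBS = tert-butyldimethylsilyl.
- IDPi = BINOL-derived imidodiphosphorimidate Brønsted acid with N-triflyl groups and 3,3'-aryl substituents.
- The sense of induction of the IDPi catalyst cannot be derived from precedent for this substrate class. The route is written for whichever form favours the (2R,3R) product.

## Route

Step 1
Reactants: 1 2,4,6-trihydroxyacetophenone; 2 geranyl bromide
Product: 3 1-(3-geranyl-2,4,6-trihydroxyphenyl)ethanone
Conditions: K2CO3, acetone, reflux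
Reagents that add atoms: none
Why: C-allylation of the ambident acylphloroglucinol phenolate (Friedel–Crafts-like SN2 alkylation) has close precedent, the two free ring positions of 1 are equivalent so only one mono-C-geranyl isomer can form, and SN2 attack at the primary allylic carbon keeps the E alkene.

Step 2
Reactants: 3 1-(3-geranyl-2,4,6-trihydroxyphenyl)ethanone
Product: 4 1-[3-geranyl-2-hydroxy-4,6-bis(methoxymethoxy)phenyl]ethanone
Conditions: MOMCl (2.2 equiv), iPr2NEt, CH2Cl2, 0 °C → rt
Reagents that add atoms: chloromethyl methyl ether (MOMCl), COCCl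
Why: Williamson-type MOM protection takes the non-chelated 4-OH and the less hindered 6-OH, whereas the 2-OH, wedged between acetyl and geranyl and held in the hydrogen bond to the carbonyl oxygen, should stay free.

Step 3
Reactants: 4 1-[3-geranyl-2-hydroxy-4,6-bis(methoxymethoxy)phenyl]ethanone
Product: 5 1-[3-geranyl-2-methoxy-4,6-bis(methoxymethoxy)phenyl]ethanone
Conditions: MeI (excess), K2CO3, DMF, 40 °C
Reagents that add atoms: iodomethane, CI
Why: Williamson ether synthesis at the only free phenol places the methyl group on the oxygen next to the geranyl chain (the later 5-OMe beside C6) and leaves MOM ethers and alkenes untouched.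

Step 4
Reactants: 5 1-[3-geranyl-2-methoxy-4,6-bis(methoxymethoxy)phenyl]ethanone
Product: 7 1-[3-geranyl-2-methoxy-4,6-bis(methoxymethoxy)phenyl]-2-hydroxyethanone, via potassium enolate 6 (not isolated)
Conditions: KN(SiMe3)2, THF, −78 °C; then 2-(phenylsulfonyl)-3-phenyloxaziridine, −78 °C; aq NH4Cl
Reagents that add atoms: 2-(phenylsulfonyl)-3-phenyloxaziridine, O=S(=O)(N1OC1c1ccccc1)c1ccccc1
Why: Davis oxidation, in which the methyl group is the only enolisable site and the N-sulfonyloxaziridine transfers oxygen to the enolate carbon at low temperature without touching the two trisubstituted alkenes that a peracid-based Rubottom oxidation would epoxidise.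

Step 5
Reactants: 7 1-[3-geranyl-2-methoxy-4,6-bis(methoxymethoxy)phenyl]-2-hydroxyethanone
Product: 8 1-(3-geranyl-4,6-dihydroxy-2-methoxyphenyl)-2-hydroxyethanone
Conditions: conc. HCl (cat.), MeOH, 40 °C
Reagents that add atoms: none
Why: Acid-catalysed acetal exchange with methanol cleaves both aryl MOM ethers under the dilute conditions routine for prenylated phenols, mild enough to avoid chroman formation between the freed 4-OH and the geranyl alkene.

Step 6
Reactants: 9 4-(tert-butyldimethylsilyloxy)benzaldehyde
Product: 10 4-(tert-butyldimethylsilyloxy)benzaldehyde dimethyl acetal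
Conditions: HC(OMe)3, pyridinium p-toluenesulfonate (cat.), MeOH, rt; Et3N quench
Reagents that add atoms: trimethyl orthoformate, COC(OC)OC
Why: Acid-catalysed acetalisation with the orthoester as methoxy donor and water scavenger, under which the aryl TBS ether is stable.

Step 7
Reactants: 8 1-(3-geranyl-4,6-dihydroxy-2-methoxyphenyl)-2-hydroxyethanone; 10 4-(tert-butyldimethylsilyloxy)benzaldehyde dimethyl acetal
Product: 11 (±)-2-[4-(TBSO)phenyl]-7-geranyl-8-hydroxy-6-methoxy-2H-1,3-benzodioxepin-5(4H)-one
Conditions: pyridinium p-toluenesulfonate (5 mol %), toluene, 5 Å molecular sieves, 45 °C, MeOH removed under reduced pressure; Et3N-deactivated silica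
Reagents that add atoms: none
Why: Transacetalisation under thermodynamic control, in which the 6-OH and the primary omega-OH sit cis on the rigid backbone C(aryl)=C(aryl)–C(=O)–CH2 (as in the cis-but-2-ene-1,4-diols that readily give 1,3-dioxepines), removal of methanol drives closure of the seven-membered ring, the para 4-OH cannot form a cyclic acetal, and the new acetal centre may be racemic because step 10 erases it.

Step 8
Reactants: 11 (±)-2-[4-(TBSO)phenyl]-7-geranyl-8-hydroxy-6-methoxy-2H-1,3-benzodioxepin-5(4H)-one
Product: 12 (±)-8-(TBSO)-2-[4-(TBSO)phenyl]-7-geranyl-6-methoxy-2H-1,3-benzodioxepin-5(4H)-one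
Conditions: TBSCl, imidazole, CH2Cl2, rt
Reagents that add atoms: tert-butyldimethylsilyl chloride, CC(C)(C)[Si](C)(C)Cl
Why: Imidazole-promoted silylation of the only free OH removes the last proton source before the key step and does not disturb the acetal.

Step 9
Reactants: 12 (±)-8-(TBSO)-2-[4-(TBSO)phenyl]-7-geranyl-6-methoxy-2H-1,3-benzodioxepin-5(4H)-one
Product: 14 (±)-5,8-bis(TBSO)-2-[4-(TBSO)phenyl]-7-geranyl-6-methoxy-2H-1,3-benzodioxepine, via potassium enolate 13 (not isolated)
Conditions: KN(SiMe3)2, THF, −78 °C; TBSCl, DMPU, −78 → −20 °C; pH 7 buffer, Et3N-deactivated silica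
Reagents that add atoms: tert-butyldimethylsilyl chloride, CC(C)(C)[Si](C)(C)Cl
Why: Hard enolisation and O-silylation (silyl enol ether formation), in which the CH2 between O3 and the ketone is the only acidic site, the ring fixes the alkene geometry, and base-only conditions avoid the premature acetal ionisation that a silyl triflate could cause.

Step 10
Reactants: 14 (±)-5,8-bis(TBSO)-2-[4-(TBSO)phenyl]-7-geranyl-6-methoxy-2H-1,3-benzodioxepine
Product: 16 (2R,3R)-3,7-bis(TBSO)-2-[4-(TBSO)phenyl]-6-geranyl-5-methoxychroman-4-one, via ring-opened oxocarbenium ion 15 (not isolated)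
Conditions: IDPi (3 mol %, enantiomer chosen for the configuration of 16), toluene, −60 → −30 °C, strict exclusion of moisture
Reagents that add atoms: none
Why: Proposed new method: the IDPi acid protodesilylates a trace of 14 to a silylium–IDPi ion pair, which silylates the enol-ether oxygen O3 and breaks the acetal bond C2–O3, so that the seven-membered ring opens to oxocarbenium ion 15 (still tied to ring A through O1 and stabilised by the 4-silyloxyphenyl ring B); C3 of the 1,2-bis(silyloxy)alkene then attacks C2 and the silylium ion leaves O4 for the next molecule of 14, which amounts to a 1,2 shift of C2 from O3 to C3 and an isomerisation of 14 into 16. The closest known reaction types are the Petasis–Ferrier rearrangement of cyclic enol acetals, the Lewis-acid ring contraction of 4,5-dihydro-1,3-dioxepines to tetrahydrofurans, the anomeric oxygen-to-carbon rearrangement of acetal-tethered silyl enol ethers and the silylium-based counteranion-directed asymmetric Mukaiyama aldol addition to acetal-derived oxocarbenium ions; new are the 1,2 sense of the shift, the seven-to-six contraction and the enantioconvergent use of a racemic acetal. Ring C closes in a 6-(enolendo)-endo-trig mode, C2 and C3 being only one atom (O3) apart when the ion forms. C2 is planar in 15, so its configuration and, through the closing half-chair, that of C3 should be set by the chiral IDPi anion that shields one face of the cation, while the 2,3-trans relation should follow from ring B and the bulky 3-OTBS group staying anti in the half-chair, which relaxes to the diequatorial and thermodynamically preferred isomer. Needed are C- over O-recombination, attack through C3 and not C4, and loss of the stereochemical memory of the acetal: return to O3 only regenerates 14, attack through C3 leaves the charge on C4 where OTBS and the trioxygenated ring A stabilise it whereas attack through C4 would be a 5-(enolexo)-endo-trig closure at a fully substituted carbon, and reversible ionisation of either acetal C–O bond should racemise C2 of 14 faster than the C–C bond forms. The geranyl alkenes, para to O1 across ring A, cannot reach C2, no free OH or other proton source is present, and the aryl silyl ethers are inert to the silylium catalyst.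

Step 11
Reactants: 16 (2R,3R)-3,7-bis(TBSO)-2-[4-(TBSO)phenyl]-6-geranyl-5-methoxychroman-4-one
Product: 17 (2R,3R)-6-geranyl-3,7-dihydroxy-2-(4-hydroxyphenyl)-5-methoxychroman-4-one
Conditions: Et3N·3HF, THF, 0 °C → rt
Reagents that add atoms: none
Why: Fluoride-mediated desilylation with the slightly acidic Et3N·3HF removes the two aryl and the secondary TBS ethers without the base that would epimerise C2 and C3 or contract ring C to the auronol and without the strong acid that would cyclise the geranyl chain, so both stereocentres are retained.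

## Compound list

1 | 2,4,6-trihydroxyacetophenone | CC(=O)c1c(O)cc(O)cc1O | starting material
2 | geranyl bromide | BrC/C=C(\C)CCC=C(C)C | starting material
3 | 1-(3-geranyl-2,4,6-trihydroxyphenyl)ethanone | CC(=O)c1c(O)cc(O)c(C/C=C(\C)CCC=C(C)C)c1O | intermediate
4 | 1-[3-geranyl-2-hydroxy-4,6-bis(methoxymethoxy)phenyl]ethanone | CC(=O)c1c(OCOC)cc(OCOC)c(C/C=C(\C)CCC=C(C)C)c1O | intermediate
5 | 1-[3-geranyl-2-methoxy-4,6-bis(methoxymethoxy)phenyl]ethanone | CC(=O)c1c(OCOC)cc(OCOC)c(C/C=C(\C)CCC=C(C)C)c1OC | intermediate
6 | potassium enolate of 5 (not isolated) | [K+].C=C([O-])c1c(OCOC)cc(OCOC)c(C/C=C(\C)CCC=C(C)C)c1OC | intermediate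
7 | 1-[3-geranyl-2-methoxy-4,6-bis(methoxymethoxy)phenyl]-2-hydroxyethanone | OCC(=O)c1c(OCOC)cc(OCOC)c(C/C=C(\C)CCC=C(C)C)c1OC | intermediate
8 | 1-(3-geranyl-4,6-dihydroxy-2-methoxyphenyl)-2-hydroxyethanone | OCC(=O)c1c(O)cc(O)c(C/C=C(\C)CCC=C(C)C)c1OC | intermediate
9 | 4-(tert-butyldimethylsilyloxy)benzaldehyde | O=Cc1ccc(O[Si](C)(C)C(C)(C)C)cc1 | starting material
10 | 4-(tert-butyldimethylsilyloxy)benzaldehyde dimethyl acetal | COC(OC)c1ccc(O[Si](C)(C)C(C)(C)C)cc1 | intermediate
11 | (±)-2-[4-(TBSO)phenyl]-7-geranyl-8-hydroxy-6-methoxy-2H-1,3-benzodioxepin-5(4H)-one (racemic acetal carbon) | COc1c(C/C=C(\C)CCC=C(C)C)c(O)cc2c1C(=O)COC(c1ccc(O[Si](C)(C)C(C)(C)C)cc1)O2 | intermediate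
12 | (±)-8-(TBSO)-2-[4-(TBSO)phenyl]-7-geranyl-6-methoxy-2H-1,3-benzodioxepin-5(4H)-one | COc1c(C/C=C(\C)CCC=C(C)C)c(O[Si](C)(C)C(C)(C)C)cc2c1C(=O)COC(c1ccc(O[Si](C)(C)C(C)(C)C)cc1)O2 | intermediate
13 | potassium enolate of 12 (not isolated) | [K+].COc1c(C/C=C(\C)CCC=C(C)C)c(O[Si](C)(C)C(C)(C)C)cc2c1C([O-])=COC(c1ccc(O[Si](C)(C)C(C)(C)C)cc1)O2 | intermediate
14 | (±)-5,8-bis(TBSO)-2-[4-(TBSO)phenyl]-7-geranyl-6-methoxy-2H-1,3-benzodioxepine (cyclic enol silane acetal) | COc1c(C/C=C(\C)CCC=C(C)C)c(O[Si](C)(C)C(C)(C)C)cc2c1C(O[Si](C)(C)C(C)(C)C)=COC(c1ccc(O[Si](C)(C)C(C)(C)C)cc1)O2 | intermediate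
15 | ring-opened aryloxy(aryl)oxocarbenium ion bearing the 1,2-bis(TBSO)vinyl group on ring A, O3 cis to ring A, counterion IDPi anion, extra TBS from the catalytic cycle (not isolated) | COc1c(C/C=C(\C)CCC=C(C)C)c(O[Si](C)(C)C(C)(C)C)cc([O+]=Cc2ccc(O[Si](C)(C)C(C)(C)C)cc2)c1/C(O[Si](C)(C)C(C)(C)C)=C\O[Si](C)(C)C(C)(C)C | intermediate
16 | (2R,3R)-3,7-bis(TBSO)-2-[4-(TBSO)phenyl]-6-geranyl-5-methoxychroman-4-one | COc1c(C/C=C(\C)CCC=C(C)C)c(O[Si](C)(C)C(C)(C)C)cc2c1C(=O)[C@H](O[Si](C)(C)C(C)(C)C)[C@@H](c1ccc(O[Si](C)(C)C(C)(C)C)cc1)O2 | intermediate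
17 | (2R,3R)-6-geranyl-3,7-dihydroxy-2-(4-hydroxyphenyl)-5-methoxychroman-4-one | COc1c(C/C=C(\C)CCC=C(C)C)c(O)cc2c1C(=O)[C@H](O)[C@@H](c1ccc(O)cc1)O2 | target

## Step count and risks

Total step count: 11. Longest linear sequence: 10 (steps 1 to 5 and 7 to 11).

**Step 10.**
- What may go wrong: the ion pair may collapse with retention of the acetal configuration before it loses its stereochemical memory, which would erode enantioselectivity. Facial and cis/trans control in the half-chair may be poor. The large substrate may not turn over in the catalyst pocket.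
- Fallback (known chemistry), setting out from 5 and returning at 17: Claisen–Schmidt condensation of 5 with 4-(methoxymethoxy)benzaldehyde (KOH, EtOH, rt) should give (E)-1-[3-geranyl-2-methoxy-4,6-bis(methoxymethoxy)phenyl]-3-[4-(methoxymethoxy)phenyl]prop-2-en-1-one F1. Juliá–Colonna epoxidation (poly-L-leucine, urea–H2O2, DBU, THF) is a nucleophilic epoxidation that ignores the geranyl alkenes. It should give [3-geranyl-2-methoxy-4,6-bis(methoxymethoxy)phenyl]{(2R,3S)-3-[4-(methoxymethoxy)phenyl]oxiran-2-yl}methanone F2. HCl in MeOH at 45 °C then removes the three MOM groups. The freed ortho phenol opens the epoxide at the benzylic carbon with inversion (6-endo), the alpha carbon keeping its configuration as C3, to give 17.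

**Step 7.**
- What may go wrong: closure of the seven-membered mixed aryl alkyl acetal may lose against oligomeric acetals. The labile acetal may also ionise and hydrolyse during isolation.
- Fallback, setting out from 8 and returning at 11: persilylation of 8 (Me3SiCl, Et3N, CH2Cl2) should give the tris(trimethylsilyl) ether of 8 F3. This reacts with aldehyde 9 under kinetic, water-free silyl-transfer acetalisation (Me3SiOTf cat., CH2Cl2, −78 °C) to give the 8-O-trimethylsilyl analogue of 11 F4. Brief methanolysis of its very labile aryl trimethylsilyl ether at rt returns 11.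

**Step 4.**
- What may go wrong: the enolate may add to the sulfonimine by-product, the hindered ketone may enolise incompletely, or further oxidation of the product alkoxide may set in.
- Fallback, setting out from 5 and returning at 8: hypervalent-iodine alpha-hydroxylation (PhI(OAc)2, KOH, MeOH, 0 °C → rt) leaves isolated alkenes and MOM ethers alone. It should give 2-[3-geranyl-2-methoxy-4,6-bis(methoxymethoxy)phenyl]-2,2-dimethoxyethanol F5. Aqueous HCl in MeOH at 40 °C then hydrolyses the ketal and both MOM ethers in one operation to 8.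

## Further compounds

F1 | step 10 | (E)-1-[3-geranyl-2-methoxy-4,6-bis(methoxymethoxy)phenyl]-3-[4-(methoxymethoxy)phenyl]prop-2-en-1-one | COCOc1cc(OCOC)c(C/C=C(\C)CCC=C(C)C)c(OC)c1C(=O)/C=C/c1ccc(OCOC)cc1
F2 | step 10 | [3-geranyl-2-methoxy-4,6-bis(methoxymethoxy)phenyl]{(2R,3S)-3-[4-(methoxymethoxy)phenyl]oxiran-2-yl}methanone | COCOc1cc(OCOC)c(C/C=C(\C)CCC=C(C)C)c(OC)c1C(=O)[C@@H]1O[C@H]1c1ccc(OCOC)cc1
F3 | step 7 | tris(trimethylsilyl) ether of 8 | C[Si](C)(C)OCC(=O)c1c(O[Si](C)(C)C)cc(O[Si](C)(C)C)c(C/C=C(\C)CCC=C(C)C)c1OC
F4 | step 7 | 8-O-trimethylsilyl analogue of 11 (racemic acetal carbon) | COc1c(C/C=C(\C)CCC=C(C)C)c(O[Si](C)(C)C)cc2c1C(=O)COC(c1ccc(O[Si](C)(C)C(C)(C)C)cc1)O2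
F5 | step 4 | 2-[3-geranyl-2-methoxy-4,6-bis(methoxymethoxy)phenyl]-2,2-dimethoxyethanol | COC(CO)(OC)c1c(OCOC)cc(OCOC)c(C/C=C(\C)CCC=C(C)C)c1OC
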